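The 3,7-dioxabicyclo[3.3.0]octane core (ring A: C1–C2–O3–C4–C5, phenolic aryl on C2; ring B: C5–C6–O7–C8–C1, trimethoxyphenyl on C6) is cut at the shared C1–C5 bond and at the benzylic C2–O3 bond. The feature used is that C5 lies between C4–O3 and C6–O7. A C4–C5 oxirane delivers a C5 radical, O7 holds a styrene within 5-exo reach, and the C4 oxygen is left poised over C2. One flask therefore builds ring B, then ring A, and sets C5, C1 and C2 from C6 alone. The substrate is an enantioenriched oxiranyl(trimethoxyphenyl)methyl ether of an O-silylated sinapyl alcohol.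

Key step: step 8

Remarks on the chemistry
- Configuration: in core numbering the target is (1S,2R,5S,6R), with H1 and H5 cis and both aryl groups on the convex (exo) face. In furo[3,4-c]furan numbering this is (1R,3aS,4R,6aS).
- Only C6 of the precursor must be enantiopure. C5 becomes a planar radical, so its oxirane configuration (R, the erythro isomer that the Sharpless reaction delivers) does not affect the product.
- The benzylic C2 radical cannot persist until iodine is added. A second Cp2TiCl captures it, so two equivalents of trivalent titanium are consumed per molecule.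
- No acid is planned once ring A exists. Ionisation at C2 or C6 is reversible and levels exo and endo aryl groups to a mixture, so it cannot repair them. C2 therefore rests on kinetic closure, and any epimer would be removed by chromatography.
- Assumption: vinylmagnesium bromide in THF, anhydrous t-BuOOH in decane and diisopropyl L-(+)-tartrate (L-(+)-DIPT) are purchased.

Step 1
Reactants: 1 3,4,5-trimethoxybenzaldehyde; 2 vinylmagnesium bromide
Product: 3 (±)-1-(3,4,5-trimethoxyphenyl)prop-2-en-1-ol
Conditions: THF, 0 °C; then sat. aq. NH4Cl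
Reagents that add atoms: none
Why: Grignard 1,2-addition of a vinyl nucleophile to a non-enolisable aromatic aldehyde is reliable, and the new carbinol centre (future C6) is deliberately formed racemic and sorted in step 2.

Step 2
Reactants: 3 (±)-1-(3,4,5-trimethoxyphenyl)prop-2-en-1-ol
Product: 4 (S)-[(2R)-oxiran-2-yl](3,4,5-trimethoxyphenyl)methanol (erythro)
Conditions: Ti(OiPr)4 (0.15 equiv), L-(+)-DIPT (0.2 equiv), t-BuOOH (0.45 equiv), 4 Å MS, CH2Cl2, −20 °C
Reagents that add atoms: tert-butyl hydroperoxide, CC(C)(C)OO
Why: In this Sharpless kinetic resolution by asymmetric epoxidation the (R)-carbinol is the matched, fast-reacting enantiomer with L-(+)-DIPT, so with the oxidant limiting it alone should be converted into the erythro epoxy alcohol (C6 fixed by selection, C5 by the tartrate-controlled alkene face), while the (S)-alcohol stays behind and is removed by chromatography.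

Step 3
Reactants: 5 syringaldehyde
Product: 6 4-[(tert-butyldimethylsilyl)oxy]-3,5-dimethoxybenzaldehyde
Conditions: TBSCl, imidazole, DMF, rt
Reagents that add atoms: tert-butyldimethylsilyl chloride, CC(C)(C)[Si](C)(C)Cl
Why: Imidazole-promoted silylation of a phenol is standard, and the resulting aryl TBS ether, shielded by two ortho methoxy groups, tolerates hydride, PBr3, trivalent titanium and iodine and leaves with fluoride under non-acidic conditions.

Step 4
Reactants: 6 4-[(tert-butyldimethylsilyl)oxy]-3,5-dimethoxybenzaldehyde; 7 triethyl phosphonoacetate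
Product: 8 ethyl (2E)-3-{4-[(tert-butyldimethylsilyl)oxy]-3,5-dimethoxyphenyl}prop-2-enoate
Conditions: NaH (1.15 equiv), 7 (1.2 equiv), THF, 0 °C → rt
Reagents that add atoms: none
Why: Horner–Wadsworth–Emmons olefination of an aromatic aldehyde with a stabilised phosphonate anion should give the E-enoate, and keeping the base slightly below the phosphonate leaves nothing that could attack the aryl silyl ether.

Step 5
Reactants: 8 ethyl (2E)-3-{4-[(tert-butyldimethylsilyl)oxy]-3,5-dimethoxyphenyl}prop-2-enoate
Product: 9 (2E)-3-{4-[(tert-butyldimethylsilyl)oxy]-3,5-dimethoxyphenyl}prop-2-en-1-ol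
Conditions: i-Bu2AlH (DIBAL-H, 2.3 equiv), CH2Cl2, −78 °C; then aq. potassium sodium tartrate
Reagents that add atoms: none
Why: 1,2-Reduction of a conjugated ester with two hydride equivalents of i-Bu2AlH at low temperature should stop at the allylic alcohol without touching the alkene geometry or the silyl ether.

Step 6
Reactants: 9 (2E)-3-{4-[(tert-butyldimethylsilyl)oxy]-3,5-dimethoxyphenyl}prop-2-en-1-ol
Product: 10 tert-butyl{4-[(1E)-3-bromoprop-1-en-1-yl]-2,6-dimethoxyphenoxy}dimethylsilane
Conditions: PBr3 (0.4 equiv), Et2O, 0 °C; aqueous wash, used at once without chromatography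
Reagents that add atoms: phosphorus tribromide, BrP(Br)Br
Why: Bromination of a primary allylic alcohol through its phosphite ester (SN2 by bromide) is fast at 0 °C, the conjugated E primary bromide is also the thermodynamic allylic isomer, and immediate use allows for the lability of this electron-rich bromide.

Step 7
Reactants: 4 (S)-[(2R)-oxiran-2-yl](3,4,5-trimethoxyphenyl)methanol; 10 tert-butyl{4-[(1E)-3-bromoprop-1-en-1-yl]-2,6-dimethoxyphenoxy}dimethylsilane
Product: 11 (2R)-2-[(S)-{[(2E)-3-{4-[(tert-butyldimethylsilyl)oxy]-3,5-dimethoxyphenyl}prop-2-en-1-yl]oxy}(3,4,5-trimethoxyphenyl)methyl]oxirane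
Conditions: NaH (1.1 equiv, added last to 4 + 10), Bu4NI (0.1 equiv), THF, −20 → 0 °C
Reagents that add atoms: none
Why: In this Williamson ether synthesis with a very reactive primary allylic bromide, adding the base last in aprotic THF lets the oxygen be alkylated as soon as it is deprotonated, which should suppress Payne migration of the oxirane and silyl transfer from the phenol, and no stereocentre is touched.

Step 8
Reactants: 11 (2R)-2-[(S)-{[(2E)-3-{4-[(tert-butyldimethylsilyl)oxy]-3,5-dimethoxyphenyl}prop-2-en-1-yl]oxy}(3,4,5-trimethoxyphenyl)methyl]oxirane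
Product: 14 O-TBS ether of the target (core 1S,2R,5S,6R; both aryl groups exo), via benzyltitanium alkoxide 12 (not isolated), via benzylic iodide 13 (not isolated)
Conditions: Cp2TiCl2 (2.5 equiv), Zn, THF, rt, green Cp2TiCl solution decanted from Zn and added slowly to 11 in THF, rt; then I2 (1.5 equiv), THF, rt → 40 °C
Reagents that add atoms: none
Why: Cp2TiCl (trivalent titanium) transfers one electron to the oxirane, which opens to the secondary C5 radical with the C4 oxygen bound to tetravalent titanium; this is the titanocene-mediated reductive epoxide opening with radical cyclisation (Nugent–RajanBabu reaction), whose iodine-terminated form is established for epoxy cinnamyl ethers. Ring B closes by 5-exo-trig addition of C5 to C1 of the styrene, and a second Cp2TiCl intercepts the C2 benzylic radical to give 12. Iodine cleaves the C2–Ti bond to iodide 13, which the electron-rich aryl group loosens, and the C4 titanium alkoxide closes ring A by 5-exo-tet displacement (5-exo-trig if the free aryl-stabilised cation intervenes). C5 and C1 are controlled by C6 through a chair-like 5-hexenyl transition state with the trimethoxyphenyl group pseudo-equatorial (C6 aryl trans to the C4 arm) and with the usual cis preference between the substituent on the radical carbon and the new side chain (C4 and C2 arms cis, hence H1/H5 cis), and a trans adduct cannot bridge and would be removed as a monocyclic by-product. C2 is set kinetically, the aryl group taking the convex face away from C8H2, as in the closure of quinone methides derived from sinapyl alcohol. The step needs cyclisation to outrun capture of the C5 radical by titanium, which would end in deoxygenation; the conjugated E acceptor makes ring closure fast, and slow addition of Cp2TiCl to 11 keeps the trap dilute.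

Step 9
Reactants: 14 O-TBS ether of the target
Product: 15 2,6-dimethoxy-4-[(1R,3aS,4R,6aS)-4-(3,4,5-trimethoxyphenyl)tetrahydro-1H,3H-furo[3,4-c]furan-1-yl]phenol (target)
Conditions: Bu4NF, AcOH (1:1, 1.1 equiv), THF, 0 °C
Reagents that add atoms: none
Why: Fluoride-driven cleavage of an aryl silyl ether is fast at 0 °C, and the acetic acid buffer protonates the phenoxide at once, so that neither base-induced quinone-methide opening at C2 nor acid ionisation of the benzylic ethers should disturb a stereocentre.

Compound list
1 | 3,4,5-trimethoxybenzaldehyde | COc1cc(C=O)cc(OC)c1OC | starting material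
2 | vinylmagnesium bromide | C=C[Mg]Br | starting material
3 | (±)-1-(3,4,5-trimethoxyphenyl)prop-2-en-1-ol | COc1cc(cc(OC)c1OC)C(O)C=C | intermediate
4 | (S)-[(2R)-oxiran-2-yl](3,4,5-trimethoxyphenyl)methanol | COc1cc(cc(OC)c1OC)[C@H](O)[C@H]1CO1 | intermediate
5 | syringaldehyde | COc1cc(C=O)cc(OC)c1O | starting material
6 | 4-[(tert-butyldimethylsilyl)oxy]-3,5-dimethoxybenzaldehyde | COc1cc(C=O)cc(OC)c1O[Si](C)(C)C(C)(C)C | intermediate
7 | triethyl phosphonoacetate | CCOC(=O)CP(=O)(OCC)OCC | starting material
8 | ethyl (2E)-3-{4-[(tert-butyldimethylsilyl)oxy]-3,5-dimethoxyphenyl}prop-2-enoate | CCOC(=O)/C=C/c1cc(OC)c(O[Si](C)(C)C(C)(C)C)c(OC)c1 | intermediate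
9 | (2E)-3-{4-[(tert-butyldimethylsilyl)oxy]-3,5-dimethoxyphenyl}prop-2-en-1-ol | OC/C=C/c1cc(OC)c(O[Si](C)(C)C(C)(C)C)c(OC)c1 | intermediate
10 | tert-butyl{4-[(1E)-3-bromoprop-1-en-1-yl]-2,6-dimethoxyphenoxy}dimethylsilane | BrC/C=C/c1cc(OC)c(O[Si](C)(C)C(C)(C)C)c(OC)c1 | intermediate
11 | (2R)-2-[(S)-{[(2E)-3-{4-[(tert-butyldimethylsilyl)oxy]-3,5-dimethoxyphenyl}prop-2-en-1-yl]oxy}(3,4,5-trimethoxyphenyl)methyl]oxirane | COc1cc(cc(OC)c1OC)[C@H](OC/C=C/c1cc(OC)c(O[Si](C)(C)C(C)(C)C)c(OC)c1)[C@H]1CO1 | intermediate
12 | ring B tetrahydrofuran with C4–O–TiCp2Cl and C2–TiCp2Cl (C1 S, C5 S, C6 R; C2 undefined; Cp drawn σ-bonded) | COc1cc(C([C@@H]2CO[C@@H](c3cc(OC)c(OC)c(OC)c3)[C@@H]2CO[Ti](Cl)(C4C=CC=C4)C4C=CC=C4)[Ti](Cl)(C4C=CC=C4)C4C=CC=C4)cc(OC)c1O[Si](C)(C)C(C)(C)C | intermediate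
13 | ring B tetrahydrofuran with C4–O–TiCp2Cl and C2–I (C1 S, C5 S, C6 R; C2 undefined; Cp drawn σ-bonded) | COc1cc(C(I)[C@@H]2CO[C@@H](c3cc(OC)c(OC)c(OC)c3)[C@@H]2CO[Ti](Cl)(C4C=CC=C4)C4C=CC=C4)cc(OC)c1O[Si](C)(C)C(C)(C)C | intermediate
14 | tert-butyl{2,6-dimethoxy-4-[(1R,3aS,4R,6aS)-4-(3,4,5-trimethoxyphenyl)tetrahydro-1H,3H-furo[3,4-c]furan-1-yl]phenoxy}dimethylsilane | COc1cc([C@@H]2OC[C@@H]3[C@H]2CO[C@H]3c2cc(OC)c(OC)c(OC)c2)cc(OC)c1O[Si](C)(C)C(C)(C)C | intermediate
15 | 2,6-dimethoxy-4-[(1R,3aS,4R,6aS)-4-(3,4,5-trimethoxyphenyl)tetrahydro-1H,3H-furo[3,4-c]furan-1-yl]phenol | COc1cc([C@@H]2OC[C@@H]3[C@H]2CO[C@H]3c2cc(OC)c(OC)c(OC)c2)cc(OC)c1O | target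

Total step count: 9
Longest linear sequence: 7 steps (5 → 6 → 8 → 9 → 10 → 11 → 14 → 15)

Steps most likely to fail

1. Step 8.
- **Risk:** The C5 radical may be captured by titanium before it cyclises, with loss of the oxirane oxygen, and facial control in the closure of ring B may be incomplete. The second half is the weaker part. Iodinolysis of a hindered benzyl–titanium bond takes place beside an easily oxidised arene. The ether closure then competes with elimination and with epimerisation at C2 by the Lewis-acidic salts.
- **Fallback (from 11, returning at 15):** The two ring closures are separated. Compound 11 is cyclised with Cp2TiCl as before, but the benzyl–titanium bond is protonated with aq. NaH2PO4 and not iodinated. This should give the monocyclic [(2R,3S,4S)-4-{4-[(tert-butyldimethylsilyl)oxy]-3,5-dimethoxybenzyl}-2-(3,4,5-trimethoxyphenyl)tetrahydrofuran-3-yl]methanol F1, a stable compound that can be freed from diastereomers. Bu4NF/AcOH then releases the free phenol F2. Oxidation of this 4-alkyl-2,6-dimethoxyphenol with Ag2O in CH2Cl2 should give the p-quinone methide F3. The cis C4 hydroxyl adds to it at C2 by 5-exo-trig oxa-conjugate addition. This is the ring-closing event by which oxidised sinapyl alcohol builds its furofuran with exo aryl groups. Only the ring carrying the free hydroxyl can be oxidised in this way, so C6 stays untouched.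

2. Step 7.
- **Risk:** The deprotonated epoxy alcohol may undergo oxirane migration (Payne rearrangement towards the aryl-substituted epoxide). The silyl group may be transferred from the phenol oxygen. The electron-rich bromide may ionise or decompose before it couples.
- **Fallback (from 4 and 6, returning at 11):** This avoids both the strong base and the cinnamyl bromide. Compound 4 is O-allylated under neutral conditions with allyl ethyl carbonate and zerovalent palladium (Pd2(dba)3, dppb, THF, 65 °C) to the allyl ether F4. Aldehyde 6 is methylenated by a Wittig reaction (Ph3PCH3Br, NaN(SiMe3)2, THF, 0 °C) to the styrene F5. Cross metathesis of F4 with an excess of F5 (second-generation Hoveyda–Grubbs catalyst, CH2Cl2, 40 °C) should give the E cinnamyl ether 11. The oxirane and the silyl ether are inert to the ruthenium carbene.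

3. Step 2.
- **Risk:** Discrimination between the two enantiomers at the chosen conversion may be incomplete, which would lower the enantiomeric purity of the harvested epoxide. Titanium may also promote opening of the terminal oxirane by alkoxide.
- **Fallback (from 3, returning at 4):** Resolution and epoxidation are separated. Acylation of 3 with vinyl acetate and immobilised Candida antarctica lipase B in MTBE at 30 °C should follow the empirical size rule for secondary alcohols (aryl large, vinyl medium). It should convert the (R)-alcohol into the (R)-acetate F6, which is separated from the unreacted (S)-alcohol. Methanolysis (K2CO3, MeOH, 0 °C) gives the (R)-allylic alcohol F7. Matched epoxidation with Ti(OiPr)4, L-(+)-DIPT and t-BuOOH at −20 °C then acts as a second selection and should deliver 4.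

Further compounds
F1 | step 8 | [(2R,3S,4S)-4-{4-[(tert-butyldimethylsilyl)oxy]-3,5-dimethoxybenzyl}-2-(3,4,5-trimethoxyphenyl)tetrahydrofuran-3-yl]methanol | COc1cc(C[C@@H]2CO[C@@H](c3cc(OC)c(OC)c(OC)c3)[C@@H]2CO)cc(OC)c1O[Si](C)(C)C(C)(C)C
F2 | step 8 | 4-{[(3S,4S,5R)-4-(hydroxymethyl)-5-(3,4,5-trimethoxyphenyl)tetrahydrofuran-3-yl]methyl}-2,6-dimethoxyphenol | COc1cc(C[C@@H]2CO[C@@H](c3cc(OC)c(OC)c(OC)c3)[C@@H]2CO)cc(OC)c1O
F3 | step 8 | p-quinone methide of F2 (C2 exocyclic methylidene on 2,6-dimethoxycyclohexa-2,5-dien-1-one, not isolated) | COC1=CC(=C[C@@H]2CO[C@@H](c3cc(OC)c(OC)c(OC)c3)[C@@H]2CO)C=C(OC)C1=O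
F4 | step 7 | (2R)-2-[(S)-(prop-2-en-1-yloxy)(3,4,5-trimethoxyphenyl)methyl]oxirane | COc1cc(cc(OC)c1OC)[C@H](OCC=C)[C@H]1CO1
F5 | step 7 | tert-butyl(4-ethenyl-2,6-dimethoxyphenoxy)dimethylsilane | C=Cc1cc(OC)c(O[Si](C)(C)C(C)(C)C)c(OC)c1
F6 | step 2 | (1R)-1-(3,4,5-trimethoxyphenyl)prop-2-en-1-yl acetate | COc1cc(cc(OC)c1OC)[C@H](OC(C)=O)C=C
F7 | step 2 | (1R)-1-(3,4,5-trimethoxyphenyl)prop-2-en-1-ol | COc1cc(cc(OC)c1OC)[C@H](O)C=C
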